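The route rests on cutting the O–C(CH3)2 bond of the 2H-pyran on ring B. Its oxygen sits on C-4′, whose only free ortho carbon (C-3′) lies between O-4′ and O-2′, while O-2′ and O-5′ are para. The key step builds this pyran in one operation on 2,5-dimethoxyphenol: phenylboronic acid tethers prenal to the phenol, the resulting benzodioxaborinine fragments to an ortho-quinone methide, and oxa-6π electrocyclization closes the ring. Oxidation gives a chromenequinone whose pyran oxygen steers a Nenitzescu-type annulation with a 2-morpholinochromone carrying the complete ring A, which closes the furan and delivers the target.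

Key step: step 1

Remark: the target has no stereocentre; positions are numbered as in isoflavonoids (C-2 to C-8a for the chromone, C-1′ to C-6′ for ring B), and compounds 1, 2, 7 and 8 are taken as commercial.

Step 1
Reactants: 1 2,5-dimethoxyphenol; 2 3-methylbut-2-enal (prenal)
Product: 5 5,8-dimethoxy-2,2-dimethyl-2H-chromene, via benzodioxaborinine 3 (not isolated), via ortho-quinone methide 4 (not isolated)
Conditions: PhB(OH)2 (1.1 equiv), propionic acid (0.3 equiv), toluene, reflux, Dean–Stark
Reagents that add atoms: none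
Why: Phenol 1, PhB(OH)2 and prenal condense to a mixed boronate in which boron activates the aldehyde and delivers its carbonyl carbon intramolecularly to C-6 of the phenol, giving the 4H-1,3,2-benzodioxaborinine 3 (a temporary B–O tether); cycloreversion with loss of PhBO then unveils the (Z)-ortho-quinone methide 4. The 1-oxatriene O=C–C=C–C=C of 4 closes by thermal disrotatory oxa-6π electrocyclization, which forms the O–C(CH3)2 bond and the six-membered 2H-pyran and is driven by rearomatization. The closest known reaction type is the phenylboronic acid-mediated synthesis of 2H-chromenes from phenols and enals (a formal [3+3] annulation). No stereocentre survives, since the benzylic centre of 3 becomes sp2 in 4. The step needs ortho- rather than para-C–C bond formation, secured by the boron tether, and a single ortho site, secured by the 2-methoxy group that blocks the other one; the only oxygen able to close the ring is the former phenol oxygen, the carbonyl of 4.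

Step 2
Reactants: 5 5,8-dimethoxy-2,2-dimethyl-2H-chromene
Product: 6 2,2-dimethyl-2H-chromene-5,8-dione
Conditions: (NH4)2Ce(NO3)6 (2.5 equiv), MeCN–H2O (2:1), 0 °C, short reaction time
Reagents that add atoms: water, O
Why: Oxidative demethylation of a 1,4-dimethoxyarene by the tetravalent cerium salt should give the para-quinone, with water supplying the carbonyl oxygens, while the brief cold reaction should leave the pyran double bond untouched.

Step 3
Reactants: 7 2′,4′,6′-trihydroxyacetophenone; 8 1-bromo-3-methylbut-2-ene (prenyl bromide)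
Product: 9 1-[2,4,6-trihydroxy-3,5-bis(3-methylbut-2-en-1-yl)phenyl]ethan-1-one
Conditions: 8 (2.2 equiv), 10% aq. KOH, 0 °C to rt; chromatographic removal of mono- and over-alkylated material
Reagents that add atoms: none
Why: Direct C-prenylation of an acylphloroglucinol: in water the ambident phenoxide is alkylated on carbon, and the two equivalent ring carbons should each take one prenyl group.

Step 4
Reactants: 9 1-[2,4,6-trihydroxy-3,5-bis(3-methylbut-2-en-1-yl)phenyl]ethan-1-one
Product: 11 5,7-dihydroxy-2-(methylsulfanyl)-6,8-bis(3-methylbut-2-en-1-yl)-4H-chromen-4-one, via chromene-2-thione 10 (not isolated)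
Conditions: LiN(SiMe3)2 (4.2 equiv), THF, −78 to −10 °C; CS2, to rt; 1 M HCl; then MeI (1.05 equiv), NaHCO3, acetone, 0 °C
Reagents that add atoms: carbon disulfide, S=C=S; iodomethane, CI
Why: The polylithiated ketone enolate should add to CS2 (Claisen-type thioacylation), the beta-oxo dithioate closes onto either of the two equivalent ortho-hydroxyls with loss of H2S, and the soft thiolate sulfur of 10 is methylated in preference to the phenols, giving the alpha-oxo ketene O,S-acetal.

Step 5
Reactants: 11 5,7-dihydroxy-2-(methylsulfanyl)-6,8-bis(3-methylbut-2-en-1-yl)-4H-chromen-4-one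
Product: 12 5-hydroxy-2-(methylsulfanyl)-6,8-bis(3-methylbut-2-en-1-yl)-4-oxo-4H-chromen-7-yl acetate
Conditions: Ac2O (1.05 equiv), pyridine, DMAP (cat.), CH2Cl2, 0 °C
Reagents that add atoms: acetic anhydride, CC(=O)OC(C)=O
Why: Chemoselective O-acetylation: the 5-OH is locked in a hydrogen bond to the C-4 carbonyl, so only the 7-OH should be acylated.

Step 6
Reactants: 12 5-hydroxy-2-(methylsulfanyl)-6,8-bis(3-methylbut-2-en-1-yl)-4-oxo-4H-chromen-7-yl acetate
Product: 13 2,2-dimethyl-8-(methylsulfanyl)-6-(3-methylbut-2-en-1-yl)-10-oxo-3,4-dihydro-2H,10H-pyrano[2,3-f]chromen-5-yl acetate (dihydropyran fused through O-5 and C-6 of the chromone; 7-OAc; 8-prenyl)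
Conditions: anhydrous p-TsOH (0.2 equiv), toluene, 60 °C, stopped at full conversion of 12
Reagents that add atoms: none
Why: Acid-catalysed intramolecular Markovnikov hydroalkoxylation of an ortho-prenylphenol to a 2,2-dimethylchroman: with O-7 acetylated only the 5-OH can trap the tertiary cation of the C-6 prenyl group, whereas the cation of the C-8 prenyl group has no hydroxyl neighbour and should revert to the alkene.

Step 7
Reactants: 13 2,2-dimethyl-8-(methylsulfanyl)-6-(3-methylbut-2-en-1-yl)-10-oxo-3,4-dihydro-2H,10H-pyrano[2,3-f]chromen-5-yl acetate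
Product: 14 5-hydroxy-2,2-dimethyl-6-(3-methylbut-2-en-1-yl)-8-(morpholin-4-yl)-3,4-dihydro-2H,10H-pyrano[2,3-f]chromen-10-one (the 2-morpholinochromone with free 7-OH)
Conditions: morpholine (neat, excess), 80 °C
Reagents that add atoms: morpholine, C1COCCN1
Why: Vinylic nucleophilic substitution (addition–elimination) at C-2 of the vinylogous thiocarbonate should replace methanethiolate by the amine, and the excess amine should cleave the aryl acetate by aminolysis, so the nucleophile for the union and the free 7-OH are produced together.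

Step 8
Reactants: 14 5-hydroxy-2,2-dimethyl-6-(3-methylbut-2-en-1-yl)-8-(morpholin-4-yl)-3,4-dihydro-2H,10H-pyrano[2,3-f]chromen-10-one; 6 2,2-dimethyl-2H-chromene-5,8-dione
Product: 16 CNP0081330.0 (target), via hydroquinone adduct 15 (not isolated)
Conditions: 6 (1.0 equiv), AcOH–CH2Cl2 (1:4), argon, rt to 40 °C; aq. Na2S2O4 wash
Reagents that add atoms: none
Why: Proposed new method: 14 is a cyclic tertiary enaminone (ketene N,O-acetal) whose C-3 should add in Michael fashion to C-6 of quinone 6, because the pyran oxygen turns the C-5 carbonyl into a vinylogous ester and leaves the C-8 carbonyl to direct attack beta to itself, as in additions to 2-alkoxy-1,4-benzoquinones; tautomerization gives hydroquinone 15, whose C-5 hydroxyl (future O-2′), ortho to the new bond, adds to protonated C-2 and expels morpholine, closing the furan without oxidant under acid too weak to touch the prenyl group or the pyran; the closest known reaction type is the Nenitzescu synthesis of 5-hydroxybenzofurans from tertiary enaminones and 1,4-benzoquinones, extended here to a 2-aminochromone.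

Compound list
1 | 2,5-dimethoxyphenol | COc1ccc(OC)c(O)c1 | starting material
2 | 3-methylbut-2-enal (prenal) | CC(C)=CC=O | starting material
3 | 5,8-dimethoxy-4-(2-methylprop-1-en-1-yl)-2-phenyl-4H-1,3,2-benzodioxaborinine (racemic) | COc1ccc(OC)c2c1OB(c1ccccc1)OC2C=C(C)C | intermediate (not isolated)
4 | (6Z)-2,5-dimethoxy-6-(3-methylbut-2-en-1-ylidene)cyclohexa-2,4-dien-1-one | O=C1C(OC)=CC=C(OC)/C1=C/C=C(C)C | intermediate (not isolated)
5 | 5,8-dimethoxy-2,2-dimethyl-2H-chromene | COc1ccc(OC)c2c1OC(C)(C)C=C2 | intermediate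
6 | 2,2-dimethyl-2H-chromene-5,8-dione | O=C1C=CC(=O)C2=C1OC(C)(C)C=C2 | intermediate
7 | 2′,4′,6′-trihydroxyacetophenone | CC(=O)c1c(O)cc(O)cc1O | starting material
8 | 1-bromo-3-methylbut-2-ene (prenyl bromide) | CC(C)=CCBr | starting material
9 | 1-[2,4,6-trihydroxy-3,5-bis(3-methylbut-2-en-1-yl)phenyl]ethan-1-one | CC(=O)c1c(O)c(CC=C(C)C)c(O)c(CC=C(C)C)c1O | intermediate
10 | 4,5,7-trihydroxy-6,8-bis(3-methylbut-2-en-1-yl)-2H-chromene-2-thione | S=C1C=C(O)c2c(O)c(CC=C(C)C)c(O)c(CC=C(C)C)c2O1 | intermediate (not isolated)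
11 | 5,7-dihydroxy-2-(methylsulfanyl)-6,8-bis(3-methylbut-2-en-1-yl)-4H-chromen-4-one | CSc1cc(=O)c2c(O)c(CC=C(C)C)c(O)c(CC=C(C)C)c2o1 | intermediate
12 | 5-hydroxy-2-(methylsulfanyl)-6,8-bis(3-methylbut-2-en-1-yl)-4-oxo-4H-chromen-7-yl acetate | CSc1cc(=O)c2c(O)c(CC=C(C)C)c(OC(C)=O)c(CC=C(C)C)c2o1 | intermediate
13 | 2,2-dimethyl-8-(methylsulfanyl)-6-(3-methylbut-2-en-1-yl)-10-oxo-3,4-dihydro-2H,10H-pyrano[2,3-f]chromen-5-yl acetate | CSc1cc(=O)c2c3OC(C)(C)CCc3c(OC(C)=O)c(CC=C(C)C)c2o1 | intermediate
14 | 5-hydroxy-2,2-dimethyl-6-(3-methylbut-2-en-1-yl)-8-(morpholin-4-yl)-3,4-dihydro-2H,10H-pyrano[2,3-f]chromen-10-one | CC(C)=CCc1c(O)c2CCC(C)(C)Oc2c2c(=O)cc(N3CCOCC3)oc12 | intermediate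
15 | 9-(5,8-dihydroxy-2,2-dimethyl-2H-chromen-6-yl)-5-hydroxy-2,2-dimethyl-6-(3-methylbut-2-en-1-yl)-8-(morpholin-4-yl)-3,4-dihydro-2H,10H-pyrano[2,3-f]chromen-10-one | CC(C)=CCc1c(O)c2CCC(C)(C)Oc2c2c(=O)c(-c3cc(O)c4OC(C)(C)C=Cc4c3O)c(N3CCOCC3)oc12 | intermediate (not isolated)
16 | CNP0081330.0: coumaronochromone (benzofuro[2,3-b]chromen-11-one core); ring A with 7-OH, 8-prenyl and a 2,2-dimethyl-3,4-dihydro-2H-pyran fused at O-5/C-6; ring B with 5′-OH and a 2,2-dimethyl-2H-pyran fused at C-3′/O-4′ | CC(C)=CCc1c(O)c2c(c3c(=O)c4c(oc13)oc1c3c(c(O)cc14)OC(C)(C)C=C3)OC(C)(C)CC2 | target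

Total step count: 8. Longest linear sequence: 6 steps (steps 3 to 8, from 7); the ring B branch (steps 1 and 2) joins at step 8.

Steps most likely to fail

1. Step 8 (Proposed new method). The Michael addition of the vinylogous carbamate carbon may be slow, it may occur at C-7 of the quinone, or the hydroquinone adduct may be oxidised by unreacted 6 before it cyclises. The fallback uses known cross-coupling chemistry, sets out from 6 and 13 and returns at 16.
 - 1,4-Addition of HBr to 6 (48% aq. HBr, CHCl3, 0 °C) should give 6-bromo-2,2-dimethyl-2H-chromene-5,8-diol F1.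
 - Miyaura borylation (B2pin2, Pd(dppf)Cl2, KOAc, dioxane, 80 °C) should give 2,2-dimethyl-6-(4,4,5,5-tetramethyl-1,3,2-dioxaborolan-2-yl)-2H-chromene-5,8-diol F2.
 - Iodination of 13 at C-3 of the chromone with N-iodosuccinimide (MeCN, 0 °C) should give 9-iodo-2,2-dimethyl-8-(methylsulfanyl)-6-(3-methylbut-2-en-1-yl)-10-oxo-3,4-dihydro-2H,10H-pyrano[2,3-f]chromen-5-yl acetate F3.
 - Suzuki–Miyaura coupling of F3 with F2 (Pd(PPh3)4, K2CO3, dioxane–H2O, 80 °C) forms the C-3–C-1′ bond. Under the same basic conditions the 2′-phenoxide should displace methanethiolate at C-2 by addition–elimination and the acetate is hydrolysed, giving 16.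

2. Step 6. The chelated 5-OH is a weak nucleophile, so the reaction may stall while the spectator C-8 prenyl group undergoes double-bond migration; loss of the acetyl group would let O-7 cyclise instead. The fallback runs from 12 to 13 by oxidative ring closure and selective reduction.
 - DDQ (1.1 equiv, benzene, reflux) should dehydrogenate the 5-hydroxy-6-prenyl unit through an ortho-quinone methide and oxa-6π closure to 2,2-dimethyl-8-(methylsulfanyl)-6-(3-methylbut-2-en-1-yl)-10-oxo-2H,10H-pyrano[2,3-f]chromen-5-yl acetate F4. The C-8 prenyl group has no free hydroxyl neighbour and should not cyclise.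
 - Diimide (2-nitrobenzenesulfonohydrazide, Et3N, CH2Cl2, rt) should then reduce the cis-disubstituted pyran double bond in preference to the trisubstituted prenyl alkene, giving 13.

3. Step 4. Incomplete formation of the tetra-anion, thiocarbonylation on oxygen, or methylation of phenoxides may erode the one-pot annulation. The fallback runs from 9 to 11 with protecting groups and the classical dianion procedure.
 - MOMCl (2.2 equiv) and i-Pr2NEt in CH2Cl2 should protect two hydroxyls and leave one chelated hydroxyl free, giving 1-[2-hydroxy-4,6-bis(methoxymethoxy)-3,5-bis(3-methylbut-2-en-1-yl)phenyl]ethan-1-one F5.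
 - KOt-Bu and CS2 in THF, then MeI, should give 5,7-bis(methoxymethoxy)-2-(methylsulfanyl)-6,8-bis(3-methylbut-2-en-1-yl)-4H-chromen-4-one F6.
 - 2 M HCl in MeOH at rt should remove both MOM groups and give 11.

Further compounds
F1 | step 8 | 6-bromo-2,2-dimethyl-2H-chromene-5,8-diol | Oc1cc(Br)c(O)c2C=CC(C)(C)Oc12
F2 | step 8 | 2,2-dimethyl-6-(4,4,5,5-tetramethyl-1,3,2-dioxaborolan-2-yl)-2H-chromene-5,8-diol | Oc1cc(B2OC(C)(C)C(C)(C)O2)c(O)c2C=CC(C)(C)Oc12
F3 | step 8 | 9-iodo-2,2-dimethyl-8-(methylsulfanyl)-6-(3-methylbut-2-en-1-yl)-10-oxo-3,4-dihydro-2H,10H-pyrano[2,3-f]chromen-5-yl acetate | CSc1c(I)c(=O)c2c3OC(C)(C)CCc3c(OC(C)=O)c(CC=C(C)C)c2o1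
F4 | step 6 | 2,2-dimethyl-8-(methylsulfanyl)-6-(3-methylbut-2-en-1-yl)-10-oxo-2H,10H-pyrano[2,3-f]chromen-5-yl acetate | CSc1cc(=O)c2c3OC(C)(C)C=Cc3c(OC(C)=O)c(CC=C(C)C)c2o1
F5 | step 4 | 1-[2-hydroxy-4,6-bis(methoxymethoxy)-3,5-bis(3-methylbut-2-en-1-yl)phenyl]ethan-1-one | CC(=O)c1c(O)c(CC=C(C)C)c(OCOC)c(CC=C(C)C)c1OCOC
F6 | step 4 | 5,7-bis(methoxymethoxy)-2-(methylsulfanyl)-6,8-bis(3-methylbut-2-en-1-yl)-4H-chromen-4-one | CSc1cc(=O)c2c(OCOC)c(CC=C(C)C)c(OCOC)c(CC=C(C)C)c2o1
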